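The cis-related methyl groups C19 (on C4) and C20 (on C10) sit 1,3-diaxial on ring A across C5, so they are made together as a CH2–S–CH2 bridge over a C5 ketone. The key step generates a methylene sulfonium ion on the C10 arm and lets C4 of the C4=C5 silyl enol ether attack it: one operation forms C4–C19, closes the thiane ring (a 3-thiabicyclo[3.3.1]nonan-9-one) and sets the C4 quaternary centre relative to C10. Its precursor is a 2-oxocyclohexane-1-carboxylate carrying the methylsulfinylmethyl group on quaternary C10 and a protected 3-hydroxypropyl chain on C4. Raney nickel later releases both methyls; ring B and the side chains follow.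

Key step: step 4

Remark: labdane numbering is used (ring A = C1–C5 and C10, ring B = C5–C10, C19 on C4, C20 on C10, C17 on C8); the ester is carried as tert-butyl and the alcohol as its TBDPS ether, and because the two faces of C5 are nearly equivalent while C19 and C20 are tied through sulfur, the 5α-hydrogen is introduced only after desulfurisation, on a lactone that locks ring A.

Step 1
Reactants: 1 tert-butyl 2-oxocyclohexane-1-carboxylate; 2 chloromethyl methyl sulfide
Product: 3 tert-butyl (1R)-1-[(methylsulfanyl)methyl]-2-oxocyclohexane-1-carboxylate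
Conditions: C2-symmetric N-spiro binaphthyl quaternary ammonium bromide (2 mol %, the enantiomer that gives the R centre), Cs2CO3 (solid), toluene, −20 °C
Reagents that add atoms: 2 chloromethyl methyl sulfide, CSCCl
Why: Asymmetric phase-transfer C-alkylation of a cyclic β-keto ester, in which the chiral ammonium enolate ion pair exposes one enolate face to the reactive α-chloro sulfide and so sets the C10 quaternary centre on a substrate with no other stereocentre; the bulky tert-butyl ester is the ester type for which this catalyst class is selective.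

Step 2
Reactants: 3 tert-butyl (1R)-1-[(methylsulfanyl)methyl]-2-oxocyclohexane-1-carboxylate; 4 tert-butyl(3-iodopropoxy)diphenylsilane
Product: 5 tert-butyl (1R)-3-{3-[(tert-butyldiphenylsilyl)oxy]propyl}-1-[(methylsulfanyl)methyl]-2-oxocyclohexane-1-carboxylate (both C3 epimers)
Conditions: LDA, THF, −78 °C; then 4, DMPU, −78 → −20 °C
Reagents that add atoms: 4 tert-butyl(3-iodopropoxy)diphenylsilane, CC(C)(C)[Si](c1ccccc1)(c1ccccc1)OCCCI
Why: Kinetic lithium enolate alkylation at C4, the only enolisable α-carbon, with a primary iodide; the new C4 centre may form as a mixture because it is flattened to the enol ether in step 4.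

Step 3
Reactants: 5 tert-butyl (1R)-3-{3-[(tert-butyldiphenylsilyl)oxy]propyl}-1-[(methylsulfanyl)methyl]-2-oxocyclohexane-1-carboxylate
Product: 6 tert-butyl (1R)-3-{3-[(tert-butyldiphenylsilyl)oxy]propyl}-1-[(methanesulfinyl)methyl]-2-oxocyclohexane-1-carboxylate (C3 and sulfur epimers)
Conditions: NaIO4, MeOH/THF/H2O, 0 °C → rt
Reagents that add atoms: sodium periodate, [Na+].[O-]I(=O)(=O)=O
Why: Periodate oxidation stops cleanly at the sulfoxide and leaves the ketone untouched; the sulfur configuration is irrelevant because it is lost in the Pummerer step.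

Step 4
Reactants: 6 tert-butyl (1R)-3-{3-[(tert-butyldiphenylsilyl)oxy]propyl}-1-[(methanesulfinyl)methyl]-2-oxocyclohexane-1-carboxylate
Product: 8 tert-butyl (1R,5R)-5-{3-[(tert-butyldiphenylsilyl)oxy]propyl}-9-oxo-3-thiabicyclo[3.3.1]nonane-1-carboxylate, via silyl enol ether thionium triflate 7 (not isolated)
Conditions: TMSOTf (4 equiv), i-Pr2NEt (6 equiv), CH2Cl2, −78 → 0 °C; aq NaHCO3
Reagents that add atoms: none
Why: TMSOTf silylates the sulfoxide oxygen and, with the amine, converts the ketone into its only possible silyl enol ether (C4=C5, since C10 is quaternary); the amine then removes a proton from the S-methyl group and loss of trimethylsilanolate leaves the methylene sulfonium ion 7. C4 of the enol ether adds to the thionium carbon (C19) and desilylation restores the C5 ketone, which is the silicon-induced Pummerer (thionium) alkylation of a silyl enol ether, used here intramolecularly as an α,α′-annulation of a cyclohexanone. The thiane ring closes in a 6-(enolendo)-endo-trig mode. The new C4 stereocentre is controlled by ring geometry: the one-carbon ketone bridge can be spanned only when the sulfur arm on C10 and the forming bond at C4 are axial on the same face, so C19 becomes cis to C20 and the silyloxypropyl chain equatorial whichever C4 or sulfur epimer enters. The step needs the thionium ion on the methyl side of sulfur (the C20 hydrogens are shielded by quaternary C10, and a thionium there has no partner that can close a ring) and C- over O-attack (the enol oxygen is silylated); low temperature and excess amine protect the tert-butyl ester and the silyl ether.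

Step 5
Reactants: 8 tert-butyl (1R,5R)-5-{3-[(tert-butyldiphenylsilyl)oxy]propyl}-9-oxo-3-thiabicyclo[3.3.1]nonane-1-carboxylate
Product: 9 tert-butyl (1S,3S)-3-{3-[(tert-butyldiphenylsilyl)oxy]propyl}-1,3-dimethyl-2-oxocyclohexane-1-carboxylate
Conditions: Raney Ni (W-2, aged in acetone), acetone/EtOH, reflux
Reagents that add atoms: none
Why: Raney nickel hydrogenolysis of both C–S bonds turns the bridge into the cis C19 and C20 methyl groups without touching the two quaternary centres, and the acetone-aged catalyst spares the hindered ketone, the ester and the silyl ether.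

Step 6
Reactants: 9 tert-butyl (1S,3S)-3-{3-[(tert-butyldiphenylsilyl)oxy]propyl}-1,3-dimethyl-2-oxocyclohexane-1-carboxylate; 10 vinylmagnesium bromide
Product: 11 tert-butyl (1S,3S)-3-{3-[(tert-butyldiphenylsilyl)oxy]propyl}-2-ethenyl-2-hydroxy-1,3-dimethylcyclohexane-1-carboxylate (C2 epimers)
Conditions: CH2=CHMgBr, LaCl3·2LiCl, THF, 0 °C → rt; aq NH4Cl
Reagents that add atoms: 10 vinylmagnesium bromide, C=C[Mg]Br
Why: Lanthanide-promoted Grignard 1,2-addition to a non-enolisable hindered ketone, with the neopentyl tert-butyl ester left alone; the carbinol configuration is immaterial because C5 becomes sp2 in step 7.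

Step 7
Reactants: 11 tert-butyl (1S,3S)-3-{3-[(tert-butyldiphenylsilyl)oxy]propyl}-2-ethenyl-2-hydroxy-1,3-dimethylcyclohexane-1-carboxylate
Product: 12 (5S,8aS)-5-{3-[(tert-butyldiphenylsilyl)oxy]propyl}-5,8a-dimethyl-3,5,6,7,8,8a-hexahydro-1H-isochromen-1-one
Conditions: TFA (5 equiv), CH2Cl2, 0 °C
Reagents that add atoms: none
Why: Acid-mediated allylic transposition with lactonisation (SN1′ type): ionisation of the tertiary allylic alcohol gives an allyl cation whose primary terminus C7 is captured by the ester carbonyl oxygen with loss of the tert-butyl group, and only the geometry with C7 cis to C10 can close, so the C5=C6 bond is locked inside a six-membered ring while the other allyl isomer returns through reversible ionisation.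

Step 8
Reactants: 12 (5S,8aS)-5-{3-[(tert-butyldiphenylsilyl)oxy]propyl}-5,8a-dimethyl-3,5,6,7,8,8a-hexahydro-1H-isochromen-1-one
Product: 13 (4aS,5S,8aS)-5-{3-[(tert-butyldiphenylsilyl)oxy]propyl}-5,8a-dimethyloctahydro-1H-isochromen-1-one
Conditions: Mn(dpm)3 (10 mol %), PhSiH3, t-BuOOH, i-PrOH, rt
Reagents that add atoms: none
Why: Metal-hydride hydrogen atom transfer hydrogenation of a hindered trisubstituted alkene: the lactone ring holds C9 equatorial, so ring A is a locked chair with C19 and C20 both axial on the β-face, and the tertiary C5 radical takes its hydrogen from the open α-face to give the trans ring fusion (5α-H).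

Step 9
Reactants: 13 (4aS,5S,8aS)-5-{3-[(tert-butyldiphenylsilyl)oxy]propyl}-5,8a-dimethyloctahydro-1H-isochromen-1-one; 14 ethyllithium
Product: 15 1-[(1S,2S,3S)-3-{3-[(tert-butyldiphenylsilyl)oxy]propyl}-2-(2-hydroxyethyl)-1,3-dimethylcyclohexyl]propan-1-one (in equilibrium with its cyclic hemiketal)
Conditions: EtLi, THF, −78 °C; aq NH4Cl at −78 °C
Reagents that add atoms: 14 ethyllithium, [Li]CC
Why: Mono-addition of an alkyllithium to a δ-lactone at low temperature, where the lithium hemiketal survives until the quench, no α-hydrogen can be removed and the neopentyl ketone resists a second addition; this brings in C8 and C17.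

Step 10
Reactants: 15 1-[(1S,2S,3S)-3-{3-[(tert-butyldiphenylsilyl)oxy]propyl}-2-(2-hydroxyethyl)-1,3-dimethylcyclohexyl]propan-1-one
Product: 16 1-[(1S,2S,3S)-3-{3-[(tert-butyldiphenylsilyl)oxy]propyl}-2-(2-iodoethyl)-1,3-dimethylcyclohexyl]propan-1-one
Conditions: I2, PPh3, imidazole, CH2Cl2, 0 °C → rt; aq NaHCO3/Na2S2O3
Reagents that add atoms: iodine, II
Why: Appel-type iodination of the primary alcohol, which drains the open hydroxy ketone from the hemiketal equilibrium.

Step 11
Reactants: 16 1-[(1S,2S,3S)-3-{3-[(tert-butyldiphenylsilyl)oxy]propyl}-2-(2-iodoethyl)-1,3-dimethylcyclohexyl]propan-1-one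
Product: 17 (4aS,5S,8aS)-5-{3-[(tert-butyldiphenylsilyl)oxy]propyl}-2,5,8a-trimethyloctahydronaphthalen-1(2H)-one (C2 epimers)
Conditions: LDA, THF, −78 °C → rt
Reagents that add atoms: none
Why: Intramolecular enolate C-alkylation, a 6-(enolendo)-exo-tet closure that is favourable for six-membered rings, joins C8 to C7 and closes ring B as a trans-decalin; only C8 can be deprotonated and its configuration is lost in step 12.

Step 12
Reactants: 17 (4aS,5S,8aS)-5-{3-[(tert-butyldiphenylsilyl)oxy]propyl}-2,5,8a-trimethyloctahydronaphthalen-1(2H)-one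
Product: 18 (4aS,5S,8aS)-5-{3-[(tert-butyldiphenylsilyl)oxy]propyl}-2,5,8a-trimethyl-3,4,4a,5,6,7,8,8a-octahydronaphthalen-1-yl trifluoromethanesulfonate
Conditions: KHMDS, THF, −78 °C; PhNTf2, −78 → 0 °C; aq NH4Cl
Reagents that add atoms: N-phenylbis(trifluoromethanesulfonimide), O=S(=O)(N(c1ccccc1)S(=O)(=O)C(F)(F)F)C(F)(F)F
Why: Deprotonation at C8, the only α-hydrogen, and O-sulfonylation of the potassium enolate give the tetrasubstituted C8=C9 enol triflate regiospecifically.

Step 13
Reactants: 18 (4aS,5S,8aS)-5-{3-[(tert-butyldiphenylsilyl)oxy]propyl}-2,5,8a-trimethyl-3,4,4a,5,6,7,8,8a-octahydronaphthalen-1-yl trifluoromethanesulfonate; 19 tributyl(vinyl)stannane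
Product: 20 (4aS,5S,8aS)-5-{3-[(tert-butyldiphenylsilyl)oxy]propyl}-1-ethenyl-2,5,8a-trimethyl-3,4,4a,5,6,7,8,8a-octahydronaphthalene
Conditions: CH2=CHSnBu3, Pd(PPh3)4 (5 mol %), LiCl, THF, reflux
Reagents that add atoms: 19 tributyl(vinyl)stannane, C=C[Sn](CCCC)(CCCC)CCCC
Why: Stille coupling of a hindered cyclohexenyl triflate with a vinylstannane in the presence of LiCl, routine for 2,6,6-trisubstituted cyclohexenyl triflates, installs C11 and C12.

Step 14
Reactants: 21 ethyl acetoacetate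
Product: 22 ethyl (2E)-3-{[(trifluoromethyl)sulfonyl]oxy}but-2-enoate
Conditions: Tf2O, aq Me4NOH, toluene, 0–10 °C
Reagents that add atoms: trifluoromethanesulfonic anhydride, O=S(=O)(OS(=O)(=O)C(F)(F)F)C(F)(F)F
Why: O-triflation of the non-chelated tetraalkylammonium enolate of a β-keto ester gives the (E)-enol triflate (OTf trans to the ester), which fixes the later C13=C14 geometry (side branch, used in step 15).

Step 15
Reactants: 20 (4aS,5S,8aS)-5-{3-[(tert-butyldiphenylsilyl)oxy]propyl}-1-ethenyl-2,5,8a-trimethyl-3,4,4a,5,6,7,8,8a-octahydronaphthalene; 22 ethyl (2E)-3-{[(trifluoromethyl)sulfonyl]oxy}but-2-enoate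
Product: 24 ethyl (2E)-5-[(4aS,5S,8aS)-5-{3-[(tert-butyldiphenylsilyl)oxy]propyl}-2,5,8a-trimethyl-3,4,4a,5,6,7,8,8a-octahydronaphthalen-1-yl]-3-methylpent-2-enoate, via B-alkyl-9-BBN adduct 23 (not isolated)
Conditions: 9-BBN, THF, 0 °C → rt; then 22, PdCl2(dppf) (5 mol %), aq K3PO4, DMF, rt
Reagents that add atoms: 22 ethyl (2E)-3-{[(trifluoromethyl)sulfonyl]oxy}but-2-enoate, CCOC(=O)/C=C(\C)OS(=O)(=O)C(F)(F)F
Why: 9-BBN adds only to the terminal carbon of the monosubstituted vinyl group, and B-alkyl Suzuki–Miyaura coupling of the alkylborane with the activated (E)-enol triflate forms C12–C13 with retention of alkene geometry, giving the (E)-enoate.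

Step 16
Reactants: 24 ethyl (2E)-5-[(4aS,5S,8aS)-5-{3-[(tert-butyldiphenylsilyl)oxy]propyl}-2,5,8a-trimethyl-3,4,4a,5,6,7,8,8a-octahydronaphthalen-1-yl]-3-methylpent-2-enoate
Product: 25 ethyl (2E)-5-[(4aS,5S,8aS)-5-(3-hydroxypropyl)-2,5,8a-trimethyl-3,4,4a,5,6,7,8,8a-octahydronaphthalen-1-yl]-3-methylpent-2-enoate
Conditions: TBAF, THF, 0 °C → rt
Reagents that add atoms: none
Why: Fluoride-induced cleavage of the silyl ether, which leaves the ester and both alkenes untouched.

Step 17
Reactants: 25 ethyl (2E)-5-[(4aS,5S,8aS)-5-(3-hydroxypropyl)-2,5,8a-trimethyl-3,4,4a,5,6,7,8,8a-octahydronaphthalen-1-yl]-3-methylpent-2-enoate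
Product: 26 ethyl (2E)-3-methyl-5-[(4aS,5S,8aS)-2,5,8a-trimethyl-5-(3-oxopropyl)-3,4,4a,5,6,7,8,8a-octahydronaphthalen-1-yl]pent-2-enoate
Conditions: Dess–Martin periodinane, CH2Cl2, rt
Reagents that add atoms: none
Why: Dess–Martin oxidation takes the primary alcohol to the aldehyde under neutral conditions without affecting the alkenes.

Step 18
Reactants: 26 ethyl (2E)-3-methyl-5-[(4aS,5S,8aS)-2,5,8a-trimethyl-5-(3-oxopropyl)-3,4,4a,5,6,7,8,8a-octahydronaphthalen-1-yl]pent-2-enoate; 27 isopropyltriphenylphosphonium iodide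
Product: 28 ethyl (2E)-3-methyl-5-[(4aS,5S,8aS)-2,5,8a-trimethyl-5-(4-methylpent-3-en-1-yl)-3,4,4a,5,6,7,8,8a-octahydronaphthalen-1-yl]pent-2-enoate
Conditions: 27, KHMDS, THF, 0 °C; then 26, −78 °C → rt
Reagents that add atoms: 27 isopropyltriphenylphosphonium iodide, CC(C)[P+](c1ccccc1)(c1ccccc1)c1ccccc1.[I-]
Why: Wittig olefination with the non-stabilised isopropylidene ylide reacts at the aldehyde only and completes the homoprenyl chain, whose terminal alkene has no E/Z isomers.

Step 19
Reactants: 28 ethyl (2E)-3-methyl-5-[(4aS,5S,8aS)-2,5,8a-trimethyl-5-(4-methylpent-3-en-1-yl)-3,4,4a,5,6,7,8,8a-octahydronaphthalen-1-yl]pent-2-enoate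
Product: 29 (2E)-3-methyl-5-[(4aS,5S,8aS)-2,5,8a-trimethyl-5-(4-methylpent-3-en-1-yl)-3,4,4a,5,6,7,8,8a-octahydronaphthalen-1-yl]pent-2-enoic acid
Conditions: LiOH, THF/MeOH/H2O, 45 °C; then aq HCl to pH 3
Reagents that add atoms: lithium hydroxide, [Li+].[OH-]
Why: Saponification of the ethyl ester; no stereocentre is epimerisable and the conjugated (E)-alkene is kept under mild hydroxide.

Compound list
1 | tert-butyl 2-oxocyclohexane-1-carboxylate | CC(C)(C)OC(=O)C1CCCCC1=O | starting material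
2 | chloromethyl methyl sulfide | CSCCl | starting material
3 | tert-butyl (1R)-1-[(methylsulfanyl)methyl]-2-oxocyclohexane-1-carboxylate | O=C1CCCC[C@]1(CSC)C(=O)OC(C)(C)C | intermediate
4 | tert-butyl(3-iodopropoxy)diphenylsilane | CC(C)(C)[Si](c1ccccc1)(c1ccccc1)OCCCI | starting material
5 | tert-butyl (1R)-3-{3-[(tert-butyldiphenylsilyl)oxy]propyl}-1-[(methylsulfanyl)methyl]-2-oxocyclohexane-1-carboxylate (C3 epimers) | CC(C)(C)[Si](c1ccccc1)(c1ccccc1)OCCCC1CCC[C@](CSC)(C(=O)OC(C)(C)C)C1=O | intermediate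
6 | tert-butyl (1R)-3-{3-[(tert-butyldiphenylsilyl)oxy]propyl}-1-[(methanesulfinyl)methyl]-2-oxocyclohexane-1-carboxylate (C3 and sulfur epimers) | CC(C)(C)[Si](c1ccccc1)(c1ccccc1)OCCCC1CCC[C@](CS(C)=O)(C(=O)OC(C)(C)C)C1=O | intermediate
7 | tert-butyl (1R)-3-{3-[(tert-butyldiphenylsilyl)oxy]propyl}-1-[(methylidenesulfonio)methyl]-2-[(trimethylsilyl)oxy]cyclohex-2-ene-1-carboxylate trifluoromethanesulfonate | C=[S+]C[C@]1(C(=O)OC(C)(C)C)CCCC(CCCO[Si](c2ccccc2)(c2ccccc2)C(C)(C)C)=C1O[Si](C)(C)C.[O-]S(=O)(=O)C(F)(F)F | intermediate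
8 | tert-butyl (1R,5R)-5-{3-[(tert-butyldiphenylsilyl)oxy]propyl}-9-oxo-3-thiabicyclo[3.3.1]nonane-1-carboxylate | CC(C)(C)[Si](c1ccccc1)(c1ccccc1)OCCC[C@]1(CSC2)CCC[C@]2(C(=O)OC(C)(C)C)C1=O | intermediate
9 | tert-butyl (1S,3S)-3-{3-[(tert-butyldiphenylsilyl)oxy]propyl}-1,3-dimethyl-2-oxocyclohexane-1-carboxylate | CC(C)(C)[Si](c1ccccc1)(c1ccccc1)OCCC[C@]1(C)CCC[C@](C)(C(=O)OC(C)(C)C)C1=O | intermediate
10 | vinylmagnesium bromide | C=C[Mg]Br | starting material
11 | tert-butyl (1S,3S)-3-{3-[(tert-butyldiphenylsilyl)oxy]propyl}-2-ethenyl-2-hydroxy-1,3-dimethylcyclohexane-1-carboxylate (C2 epimers) | CC(C)(C)[Si](c1ccccc1)(c1ccccc1)OCCC[C@]1(C)CCC[C@](C)(C(=O)OC(C)(C)C)C1(O)C=C | intermediate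
12 | (5S,8aS)-5-{3-[(tert-butyldiphenylsilyl)oxy]propyl}-5,8a-dimethyl-3,5,6,7,8,8a-hexahydro-1H-isochromen-1-one | CC(C)(C)[Si](c1ccccc1)(c1ccccc1)OCCC[C@]1(C)CCC[C@]2(C)C(=O)OCC=C12 | intermediate
13 | (4aS,5S,8aS)-5-{3-[(tert-butyldiphenylsilyl)oxy]propyl}-5,8a-dimethyloctahydro-1H-isochromen-1-one | CC(C)(C)[Si](c1ccccc1)(c1ccccc1)OCCC[C@]1(C)CCC[C@]2(C)C(=O)OCC[C@@H]12 | intermediate
14 | ethyllithium | [Li]CC | starting material
15 | 1-[(1S,2S,3S)-3-{3-[(tert-butyldiphenylsilyl)oxy]propyl}-2-(2-hydroxyethyl)-1,3-dimethylcyclohexyl]propan-1-one | CC(C)(C)[Si](c1ccccc1)(c1ccccc1)OCCC[C@]1(C)CCC[C@](C)(C(=O)CC)[C@H]1CCO | intermediate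
16 | 1-[(1S,2S,3S)-3-{3-[(tert-butyldiphenylsilyl)oxy]propyl}-2-(2-iodoethyl)-1,3-dimethylcyclohexyl]propan-1-one | CC(C)(C)[Si](c1ccccc1)(c1ccccc1)OCCC[C@]1(C)CCC[C@](C)(C(=O)CC)[C@H]1CCI | intermediate
17 | (4aS,5S,8aS)-5-{3-[(tert-butyldiphenylsilyl)oxy]propyl}-2,5,8a-trimethyloctahydronaphthalen-1(2H)-one (C2 epimers) | CC(C)(C)[Si](c1ccccc1)(c1ccccc1)OCCC[C@]1(C)CCC[C@]2(C)C(=O)C(C)CC[C@@H]12 | intermediate
18 | (4aS,5S,8aS)-5-{3-[(tert-butyldiphenylsilyl)oxy]propyl}-2,5,8a-trimethyl-3,4,4a,5,6,7,8,8a-octahydronaphthalen-1-yl trifluoromethanesulfonate | CC(C)(C)[Si](c1ccccc1)(c1ccccc1)OCCC[C@]1(C)CCC[C@]2(C)C(OS(=O)(=O)C(F)(F)F)=C(C)CC[C@@H]12 | intermediate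
19 | tributyl(vinyl)stannane | C=C[Sn](CCCC)(CCCC)CCCC | starting material
20 | (4aS,5S,8aS)-5-{3-[(tert-butyldiphenylsilyl)oxy]propyl}-1-ethenyl-2,5,8a-trimethyl-3,4,4a,5,6,7,8,8a-octahydronaphthalene | CC(C)(C)[Si](c1ccccc1)(c1ccccc1)OCCC[C@]1(C)CCC[C@]2(C)C(C=C)=C(C)CC[C@@H]12 | intermediate
21 | ethyl acetoacetate | CCOC(=O)CC(C)=O | starting material
22 | ethyl (2E)-3-{[(trifluoromethyl)sulfonyl]oxy}but-2-enoate | CCOC(=O)/C=C(\C)OS(=O)(=O)C(F)(F)F | intermediate
23 | 9-{2-[(4aS,5S,8aS)-5-{3-[(tert-butyldiphenylsilyl)oxy]propyl}-2,5,8a-trimethyl-3,4,4a,5,6,7,8,8a-octahydronaphthalen-1-yl]ethyl}-9-borabicyclo[3.3.1]nonane | CC(C)(C)[Si](c1ccccc1)(c1ccccc1)OCCC[C@]1(C)CCC[C@]2(C)C(CCB3C4CCCC3CCC4)=C(C)CC[C@@H]12 | intermediate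
24 | ethyl (2E)-5-[(4aS,5S,8aS)-5-{3-[(tert-butyldiphenylsilyl)oxy]propyl}-2,5,8a-trimethyl-3,4,4a,5,6,7,8,8a-octahydronaphthalen-1-yl]-3-methylpent-2-enoate | CC(C)(C)[Si](c1ccccc1)(c1ccccc1)OCCC[C@]1(C)CCC[C@]2(C)C(CC/C(C)=C/C(=O)OCC)=C(C)CC[C@@H]12 | intermediate
25 | ethyl (2E)-5-[(4aS,5S,8aS)-5-(3-hydroxypropyl)-2,5,8a-trimethyl-3,4,4a,5,6,7,8,8a-octahydronaphthalen-1-yl]-3-methylpent-2-enoate | OCCC[C@]1(C)CCC[C@]2(C)C(CC/C(C)=C/C(=O)OCC)=C(C)CC[C@@H]12 | intermediate
26 | ethyl (2E)-3-methyl-5-[(4aS,5S,8aS)-2,5,8a-trimethyl-5-(3-oxopropyl)-3,4,4a,5,6,7,8,8a-octahydronaphthalen-1-yl]pent-2-enoate | O=CCC[C@]1(C)CCC[C@]2(C)C(CC/C(C)=C/C(=O)OCC)=C(C)CC[C@@H]12 | intermediate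
27 | isopropyltriphenylphosphonium iodide | CC(C)[P+](c1ccccc1)(c1ccccc1)c1ccccc1.[I-] | starting material
28 | ethyl (2E)-3-methyl-5-[(4aS,5S,8aS)-2,5,8a-trimethyl-5-(4-methylpent-3-en-1-yl)-3,4,4a,5,6,7,8,8a-octahydronaphthalen-1-yl]pent-2-enoate | CC(C)=CCC[C@]1(C)CCC[C@]2(C)C(CC/C(C)=C/C(=O)OCC)=C(C)CC[C@@H]12 | intermediate
29 | (2E)-3-methyl-5-[(4aS,5S,8aS)-2,5,8a-trimethyl-5-(4-methylpent-3-en-1-yl)-3,4,4a,5,6,7,8,8a-octahydronaphthalen-1-yl]pent-2-enoic acid (CNP0237483.2) | CC(C)=CCC[C@]1(C)CCC[C@]2(C)C(CC/C(C)=C/C(=O)O)=C(C)CC[C@@H]12 | target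

Total step count: 19. Longest linear sequence: 18 steps (steps 1–13 and 15–19; step 14 is a one-step side branch).

Steps most likely to fail

Step 4. The silylated sulfoxide may ionise slowly or toward the neopentyl side, the thionium ion may be captured at oxygen, or enol ether formation at the hindered ketone may lag, so that C4–C19 bond formation loses to decomposition; the acid-labile ester could also be cleaved. The fallback sets out from 5 and forms C4–C19 first and the C19–S bond second. LDA followed by monomeric formaldehyde should give the aldol product tert-butyl (1R)-3-{3-[(tert-butyldiphenylsilyl)oxy]propyl}-3-(hydroxymethyl)-1-[(methylsulfanyl)methyl]-2-oxocyclohexane-1-carboxylate F1 as both C3 epimers. MsCl/Et3N converts it into the mesylate tert-butyl (1R)-3-{3-[(tert-butyldiphenylsilyl)oxy]propyl}-3-{[(methanesulfonyl)oxy]methyl}-1-[(methylsulfanyl)methyl]-2-oxocyclohexane-1-carboxylate F2. On warming in DMF the sulfide sulfur of the cis isomer displaces the mesylate intramolecularly to give (1R,5R)-1-(tert-butoxycarbonyl)-5-{3-[(tert-butyldiphenylsilyl)oxy]propyl}-3-methyl-9-oxo-3-thiabicyclo[3.3.1]nonan-3-ium methanesulfonate F3, and sodium thiophenolate removes the S-methyl group to return to the route at 8. The trans C3 epimer cannot close and is separated, which costs material but not stereochemical integrity.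

Step 1. Facial discrimination within the ion pair may be insufficient with this readily ionising electrophile, or O-alkylation may compete. The fallback sets out from 1 and uses a stoichiometric chiral enamine. Condensation with tert-butyl valinate (its enantiomer chosen for the drawn configuration of 3; cat. acid, toluene, water removal) gives tert-butyl 2-{[1-(tert-butoxy)-3-methyl-1-oxobutan-2-yl]amino}cyclohex-1-ene-1-carboxylate F4. Lithiation with LDA (in the solvent/additive protocol that gives the R centre) and alkylation with 2 gives tert-butyl (1R)-2-{[1-(tert-butoxy)-3-methyl-1-oxobutan-2-yl]imino}-1-[(methylsulfanyl)methyl]cyclohexane-1-carboxylate F5. Mild aqueous citric acid hydrolyses the imine, releases the auxiliary and returns to the route at 3.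

Step 7. After ionisation the allyl cation may be diverted: premature ester cleavage followed by loss of CO2, a skeletal shift next to the two quaternary carbons, or partial loss of the silyl ether. The fallback sets out from 11 and avoids the cation. Hydroboration–oxidation of the vinyl group (9-BBN; NaBO3) gives tert-butyl (1S,3S)-3-{3-[(tert-butyldiphenylsilyl)oxy]propyl}-2-hydroxy-2-(2-hydroxyethyl)-1,3-dimethylcyclohexane-1-carboxylate F6. Acid-catalysed lactonisation of the primary alcohol onto the ester (TsOH cat., toluene, 60 °C) gives (5S,8aS)-5-{3-[(tert-butyldiphenylsilyl)oxy]propyl}-4a-hydroxy-5,8a-dimethyloctahydro-1H-isochromen-1-one F7. Burgess dehydration of the tertiary alcohol, which has β-hydrogens only on C6, returns to the route at 12.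

Further compounds
F1 | step 4 | tert-butyl (1R)-3-{3-[(tert-butyldiphenylsilyl)oxy]propyl}-3-(hydroxymethyl)-1-[(methylsulfanyl)methyl]-2-oxocyclohexane-1-carboxylate (C3 epimers) | CC(C)(C)[Si](c1ccccc1)(c1ccccc1)OCCCC1(CO)CCC[C@](CSC)(C(=O)OC(C)(C)C)C1=O
F2 | step 4 | tert-butyl (1R)-3-{3-[(tert-butyldiphenylsilyl)oxy]propyl}-3-{[(methanesulfonyl)oxy]methyl}-1-[(methylsulfanyl)methyl]-2-oxocyclohexane-1-carboxylate (C3 epimers) | CC(C)(C)[Si](c1ccccc1)(c1ccccc1)OCCCC1(COS(C)(=O)=O)CCC[C@](CSC)(C(=O)OC(C)(C)C)C1=O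
F3 | step 4 | (1R,5R)-1-(tert-butoxycarbonyl)-5-{3-[(tert-butyldiphenylsilyl)oxy]propyl}-3-methyl-9-oxo-3-thiabicyclo[3.3.1]nonan-3-ium methanesulfonate | CC(C)(C)[Si](c1ccccc1)(c1ccccc1)OCCC[C@]1(C[S+](C)C2)CCC[C@]2(C(=O)OC(C)(C)C)C1=O.CS(=O)(=O)[O-]
F4 | step 1 | tert-butyl 2-{[1-(tert-butoxy)-3-methyl-1-oxobutan-2-yl]amino}cyclohex-1-ene-1-carboxylate (valinate unit drawn without its configuration here and in F5) | CC(C)C(NC1=C(C(=O)OC(C)(C)C)CCCC1)C(=O)OC(C)(C)C
F5 | step 1 | tert-butyl (1R)-2-{[1-(tert-butoxy)-3-methyl-1-oxobutan-2-yl]imino}-1-[(methylsulfanyl)methyl]cyclohexane-1-carboxylate | CC(C)C(N=C1CCCC[C@]1(CSC)C(=O)OC(C)(C)C)C(=O)OC(C)(C)C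
F6 | step 7 | tert-butyl (1S,3S)-3-{3-[(tert-butyldiphenylsilyl)oxy]propyl}-2-hydroxy-2-(2-hydroxyethyl)-1,3-dimethylcyclohexane-1-carboxylate (C2 epimers) | CC(C)(C)[Si](c1ccccc1)(c1ccccc1)OCCC[C@]1(C)CCC[C@](C)(C(=O)OC(C)(C)C)C1(O)CCO
F7 | step 7 | (5S,8aS)-5-{3-[(tert-butyldiphenylsilyl)oxy]propyl}-4a-hydroxy-5,8a-dimethyloctahydro-1H-isochromen-1-one (C4a epimers) | CC(C)(C)[Si](c1ccccc1)(c1ccccc1)OCCC[C@]1(C)CCC[C@]2(C)C(=O)OCCC12O
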